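Monday's flask holds 0.40 M of substrate and 12 mM of free catalyst. Wednesday's holds the same substrate and 100 mM of free catalyst.

the same everywhere: substrate 0.40 M

| charge | free catalyst | temperature | remark | time |
|---|---|---|---|---|
| beta | 140 mM | −15 °C | run made earlier |  |
| epsilon | 140 mM | 0 °C | run made earlier |  |
| Thursday's | 30 mM | 0 °C |  | 15 min |
| Friday's | 80 mM | 0 °C |  | 15 min |
| Saturday's | 15 mM | 0 °C |  | 15 min |
| Wednesday's | 100 mM | 0 °C |  | 15 min |
| Monday's | 12 mM | 0 °C |  | 15 min |
| Tuesday's | 48 mM | 0 °C |  | 15 min |

| run | time / min | product / % |
|---|---|---|
| beta | 1.33 | 2.2 |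
| beta | 4.00 | 12.7 |
| beta | 8.00 | 30.2 |
| beta | 12.0 | 44.6 |
| beta | 15.0 | 53.3 |
| beta | 20.0 | 66.8 |
| epsilon | 0.667 | 7.0 |
| epsilon | 2.00 | 30.7 |
| epsilon | 4.00 | 57.0 |
| epsilon | 6.00 | 73.9 |
| epsilon | 8.00 | 83.2 |
| epsilon | 10.0 | 89.1 |

(standard deviation of a reading: 0.5 percentage points)

1. the flasks by amount of product, in percent of the substrate charged, highest first, at 15 min (Thursday's / Friday's / Saturday's / Wednesday's / Monday's / Tuesday's)
2. the amount of product, in percent of the substrate charged of the flask you put first, at 15 min
3. the amount of product, in percent of the substrate charged of the flask you put last, at 15 min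

- no earlier run changes the charge of free catalyst; that part of a forecast is a guess

My bench rule is pseudo-first-order: substrate falls with a constant k, and I guess that k scales with the catalyst charge. No earlier run tests that guess. In the epsilon run, product goes from 30.7% to 89.1% between 2.00 min and 10.0 min. So I read k = 0.231 /min at 140 mM of free catalyst. Scaled to the charge and run for 15 min, Wednesday's gives 91.6% and Monday's 25.7%. The rule ranks the flasks by catalyst charge.

But the rule assumes that the catalyst comes back unharmed from each round. So I carry one ratio: the rounds demanded, N, the substrate charged over the catalyst charged, which for Monday's is 33.3. The epsilon run demands 2.86, so Monday's asks about ten times as many rounds as the epsilon run. Wednesday's demands 4.00, close to the epsilon run. A loss per round too slight to see there could grow over Monday's rounds. So I keep my figure for Wednesday's and expect Monday's to come out below its figure.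

The forecast has the same order, Wednesday's > Friday's > Tuesday's > Thursday's > Saturday's > Monday's, with 90% (80% to 96%) for the first flask and 25% (8% to 55%) for the last, each a little under my figures: “The ranking simply follows catalyst charge.”

The flasks give Wednesday's > Friday's > Tuesday's > Thursday's > Saturday's > Monday's, with 89.0% in Wednesday's and 19.6% in Monday's.

    substrate + catalyst intermediate A → spent catalyst (k = 0.00630 /M/s, Ea = 49.0 kJ/mol)
    substrate + free catalyst → catalyst intermediate A (k = 0.0470 /M/s, Ea = 42.0 kJ/mol)
    catalyst intermediate A → catalyst intermediate B (k = 0.0320 /s, Ea = 68.0 kJ/mol)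
    catalyst intermediate B → free catalyst + product (k = 0.240 /s, Ea = 70.0 kJ/mol)
    (constants at 0 °C)

In Wednesday's flask, catalyst death is the main reason for the shortfall: catalyst intermediate A meets substrate and becomes spent catalyst, and without that step Wednesday's gives 96.7% instead of 89.0%. Monday's flask makes 6.53 rounds of the 33.3 demanded, and there the same step is only a part of the gap: without it Monday's gives 26.9% instead of 19.6%. The neighbour of Wednesday's charged with 1.6 M of substrate demands 16.0 rounds and makes 3.87, with 97.2% of its catalyst charge spent and 64% of its substrate left at 15.0 min.

(The readings are calculated with made-up constants; the scatter is artificial.)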